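The skeleton is cut at C1–C11, the bond from the ketone carbon to the cyclobutane CH that is a bridgehead of the cyclohexanone ring C1–C2–C3–C4–C5–C11 (longipinane numbering, given below). Because C11 carries only hydrogen and lies 1,3-cis to C4 on the cyclobutane C4–C5–C11–C10, it is first made as the carbonyl carbon of a bridged cyclobutanone by an intramolecular ketene–diene [2+2] cycloaddition. In the key step a C1 acyl radical on the C4 side chain adds to the N-aziridinylimine of this ketone, and loss of styrene and N2 leaves C11–H. Ring closure and carbonyl removal thus occur in one operation on a bicyclo[4.1.1]octene selenoester hydrazone.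

Key step: step 15

Numbering (longipinane, used for all ring compounds and their open-chain precursors): C1 ketone carbon; C2 CH2; C3 CH–CH3; C4, C5, C10, C11 the cyclobutane carbons (C4 bonded to C3, C5 to C6, C10 carries CH3 and is bonded to C9, C11 is bonded to C1); C6 C(CH3)2; C7, C8, C9 the oxygen-bearing carbons counted from C6.

Remark: the sense of induction by the C7 silyloxy group in step 8 is an assumption from a conformational argument; the fallback for step 8 sets the same centers under auxiliary control.

Step 1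
Reactants: 1 (S)-pantolactone
Product: 2 (3S)-3-(tert-butyldimethylsilyloxy)-4,4-dimethyloxolan-2-one
Conditions: TBSCl, imidazole, DMF, rt
Reagents that add atoms: tert-butyldimethylsilyl chloride CC(C)(C)[Si](C)(C)Cl
Why: Silyl ether formation at the secondary alcohol; the stereocenter (the later C7) comes from the chiral pool and is not touched.

Step 2
Reactants: 2 silylated pantolactone
Product: 3 (2S)-2-(tert-butyldimethylsilyloxy)-4-hydroxy-N-methoxy-N,3,3-trimethylbutanamide
Conditions: MeNH(OMe)·HCl, i-PrMgCl, THF, −20 → 0 °C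
Reagents that add atoms: N,O-dimethylhydroxylamine hydrochloride CNOC.Cl
Why: Ring-opening aminolysis of the lactone by the magnesium amide gives the N-methoxy-N-methylamide; no stereocenter forms and the α-silyloxy center is not enolized at low temperature.

Step 3
Reactants: 3 hydroxy amide
Product: 4 (2S)-2-(tert-butyldimethylsilyloxy)-N-methoxy-N,3,3-trimethyl-4-oxobutanamide
Conditions: Dess–Martin periodinane, NaHCO3, CH2Cl2, 0 °C → rt
Reagents that add atoms: none
Why: Dess–Martin oxidation of the neopentyl primary alcohol gives a non-enolizable aldehyde, so no center can epimerize through it.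

Step 4
Reactants: 4 aldehyde amide
Product: 5 (2S,4E)-2-(tert-butyldimethylsilyloxy)-N-methoxy-N,3,3-trimethylhepta-4,6-dienamide
Conditions: diethyl allylphosphonate, n-BuLi, THF, −78 °C; then 4, HMPA, −78 °C → rt
Reagents that add atoms: diethyl allylphosphonate C=CCP(=O)(OCC)OCC
Why: Horner–Wadsworth–Emmons-type olefination with the lithiated allylphosphonate should react only at the aldehyde at −78 °C and give the E diene (the later C5=C4–C3=C2 unit).

Step 5
Reactants: 5 dienamide
Product: 6 (2S,4E)-2-(tert-butyldimethylsilyloxy)-3,3-dimethylhepta-4,6-dienal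
Conditions: DIBAL-H, THF, −78 °C; aq Rochelle salt
Reagents that add atoms: none
Why: Hydride reduction of the N-methoxy-N-methylamide stops at the aldehyde through the chelated tetrahedral intermediate; the α-silyloxy stereocenter is kept at −78 °C.

Step 6
Reactants: 7 methacrylic acid; 8 triphenylphosphine hydrobromide
Product: 9 (2-carboxypropyl)triphenylphosphonium bromide
Conditions: MeCN, 80 °C
Reagents that add atoms: none
Why: Phospha-Michael addition of triphenylphosphine to the protonated acrylic acid; the stereocenter formed is lost later and is left racemic.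

Step 7
Reactants: 6 dienal; 9 phosphonium salt
Product: 11 (3Z,5R,7E)-5-(tert-butyldimethylsilyloxy)-2,6,6-trimethyldeca-3,7,9-trienoic acid, via carboxylate ylide 10 (not isolated)
Conditions: 9, NaHMDS (2 equiv), THF, −78 → 0 °C; then 6, −78 °C → rt; aq NaH2PO4
Reagents that add atoms: none
Why: Wittig olefination with the non-stabilised carboxylate ylide should give the Z alkene (the later C8=C9) by kinetic cis-oxaphosphetane formation; the C2 center of the acid is of no consequence.

Step 8
Reactants: 11 trienoic acid
Product: 14 4-(tert-butyldimethylsilyloxy)-7-ethenyl-1,5,5-trimethylbicyclo[4.1.1]oct-2-en-8-one, via acyl chloride 12 (not isolated), via vinylketene 13 (not isolated)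
Conditions: 1-chloro-N,N,2-trimethylprop-1-en-1-amine, CH2Cl2, 0 °C; then slow addition to Et3N, toluene, 110 °C, high dilution
Reagents that add atoms: none
Why: Thermal intramolecular ketene–alkene [2+2] cycloaddition in the bridged mode: the ketene carbonyl carbon C11 bonds to the diene terminus C5 and C10 to the allylic carbon C4 (the usual regiochemistry of ketenes with 1,3-dienes), the tether fixes C10 and C5, suprafacial addition to the E alkene places the C4 vinyl group trans to C6, and the C7 silyloxy group is expected to sit pseudo-equatorial on the forming seven-membered ring, which puts C7–O on the C4 side.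

Step 9
Reactants: 14 bicyclic vinyl ketone
Product: 15 3-[4-(tert-butyldimethylsilyloxy)-1,5,5-trimethyl-8-oxobicyclo[4.1.1]oct-2-en-7-yl]propanal
Conditions: Rh(acac)(CO)2 (2 mol %), BIPHEPHOS (4 mol %), CO/H2 (1:1, 10 bar), toluene, 60 °C
Reagents that add atoms: carbon monoxide [C-]#[O+]
Why: Rhodium-catalysed linear-selective hydroformylation adds the C1 carbon to the terminal vinyl carbon only, since the ring alkene is shielded by a quaternary and a silyloxy-bearing neighbour; no stereocenter forms.

Step 10
Reactants: 15 keto aldehyde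
Product: 16 3-[4-(tert-butyldimethylsilyloxy)-1,5,5-trimethyl-8-oxobicyclo[4.1.1]oct-2-en-7-yl]propanoic acid
Conditions: NaClO2, NaH2PO4, 2-methylbut-2-ene, t-BuOH/H2O, rt
Reagents that add atoms: sodium chlorite [Na+].[O-]Cl=O
Why: Pinnick oxidation converts the aldehyde into the acid without affecting the strained ketone, the ring alkene (hypochlorite is scavenged) or the silyl ether.

Step 11
Reactants: 17 1-phenylethane-1,2-diol
Product: 18 1-phenylethane-1,2-diyl dimethanesulfonate
Conditions: MsCl, Et3N, CH2Cl2, 0 °C
Reagents that add atoms: methanesulfonyl chloride CS(=O)(=O)Cl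
Why: Sulfonylation of both hydroxyl groups; the racemate is used because this center is expelled as styrene in step 15.

Step 12
Reactants: 18 dimesylate
Product: 19 1-amino-2-phenylaziridine
Conditions: N2H4·H2O, pentane, rt
Reagents that add atoms: hydrazine hydrate NN.O
Why: Double N-alkylation of hydrazine (SN2 displacement, then 3-exo-tet closure) gives the N-aminoaziridine.

Step 13
Reactants: 16 keto acid; 19 1-amino-2-phenylaziridine
Product: 20 3-[4-(tert-butyldimethylsilyloxy)-1,5,5-trimethyl-8-[(2-phenylaziridin-1-yl)imino]bicyclo[4.1.1]oct-2-en-7-yl]propanoic acid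
Conditions: CH2Cl2, MgSO4, 0 °C → rt
Reagents that add atoms: none
Why: Hydrazone-type condensation at the only ketone, the strained and therefore electrophilic cyclobutanone; the C=N geometry and the aziridine center are lost later.

Step 14
Reactants: 20 aziridinylimine acid
Product: 21 Se-phenyl 3-[4-(tert-butyldimethylsilyloxy)-1,5,5-trimethyl-8-[(2-phenylaziridin-1-yl)imino]bicyclo[4.1.1]oct-2-en-7-yl]propaneselenoate
Conditions: (PhSe)2, Bu3P, CH2Cl2, rt
Reagents that add atoms: diphenyl diselenide c1ccc(cc1)[Se][Se]c1ccccc1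
Why: Phosphine-mediated selenoesterification (acyloxyphosphonium ion attacked by selenolate) gives the acyl radical precursor under neutral conditions that spare the aziridinylimine.

Step 15
Reactants: 21 selenoester aziridinylimine
Product: 24 7-(tert-butyldimethylsilyloxy)-3-demethyllongipin-8-en-1-one, via acyl radical 22 (not isolated), via bridgehead radical 23 (not isolated)
Conditions: Bu3SnH (slow addition), AIBN, benzene, 80 °C
Reagents that add atoms: none
Why: The tributyltin radical abstracts the phenylseleno group to give the C1 acyl radical 22, which adds 6-exo-trig to the C11 carbon of the C=N bond; the aminyl radical then opens the aziridine, expels styrene and N2 and leaves the C11 radical 23, which takes hydrogen from Bu3SnH. The closest known reaction type is radical cyclization onto ketone-derived N-aziridinylimines with loss of styrene and nitrogen, run here with an acyl radical from a selenoester. One ring closes, the six-membered ring C1–C2–C3–C4–C5–C11, by 6-exo-trig attack on the exocyclic C=N carbon, which turns the bicyclo[4.1.1]octene into the tricyclic longipinane core. No freely variable stereocenter arises: C11 becomes a bridgehead, the C4 side chain is axial on the cyclobutane so C1 can only bond to the C11 face turned toward C4, and hydrogen enters at the one remaining position. The step needs attack at carbon and not nitrogen and cyclization faster than reduction or decarbonylation of the acyl radical; the N–N substituent (stabilised aminyl radical, irreversible fragmentation), the relief of sp2 strain in the four-membered ring and the slow addition of tin hydride should secure this.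

Step 16
Reactants: 24 tricyclic ketone
Product: 25 7-(tert-butyldimethylsilyloxy)-3-demethyllongipina-2,8-dien-1-one
Conditions: IBX, toluene/DMSO, 70 °C
Reagents that add atoms: none
Why: IBX-mediated α,β-dehydrogenation of the ketone can only go toward C2–C3 because C11 is a bridgehead; no stereocenter is involved.

Step 17
Reactants: 25 enone
Product: 26 7-(tert-butyldimethylsilyloxy)longipin-8-en-1-one
Conditions: CuI, MeLi (2 equiv), Et2O, 0 °C; then 25, −78 → 0 °C; aq NH4Cl
Reagents that add atoms: lithium dimethylcuprate [Li+].C[Cu-]C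
Why: Conjugate addition of the cuprate to the bicyclo[3.1.1]heptenone should occur on the face of C3 turned toward C5, away from the C10 methyl group that covers the other face, which sets C3 as in the target.

Step 18
Reactants: 26 methyl ketone
Product: 27 7-(tert-butyldimethylsilyloxy)-8,9-dihydroxylongipinan-1-one
Conditions: OsO4 (5 mol %), N-methylmorpholine N-oxide, acetone/H2O, rt
Reagents that add atoms: N-methylmorpholine N-oxide C[N+]1([O-])CCOCC1; water O
Why: Upjohn syn-dihydroxylation of C8=C9 from the face anti to the allylic C7 silyloxy group, the usual sense for cyclic allylic ethers, sets C8 and C9 with both oxygens on the C11 side, trans to C7–O.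

Step 19
Reactants: 27 silyloxy diol
Product: 28 7,8,9-trihydroxylongipinan-1-one
Conditions: HF·pyridine, THF, 0 °C → rt
Reagents that add atoms: none
Why: Fluoride-mediated desilylation under mildly acidic conditions frees the C7 hydroxyl without affecting the ketone.

Step 20
Reactants: 28 triol
Product: 29 8-acetoxy-7,9-dihydroxylongipinan-1-one
Conditions: Ac2O (1.05 equiv), 2,4,6-collidine, CH2Cl2, −20 °C
Reagents that add atoms: acetic anhydride CC(=O)OC(C)=O
Why: Selective esterification: C8–OH is the only hydroxyl not next to a quaternary carbon, so one equivalent of anhydride with a weak base at low temperature should acetylate it first.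

Step 21
Reactants: 29 monoacetate
Product: 30 8-acetoxy-7,9-bis(angeloyloxy)longipinan-1-one (CNP0197834.1)
Conditions: angelic acid, 2,4,6-trichlorobenzoyl chloride, Et3N, toluene, rt; then 29, 80 °C
Reagents that add atoms: angelic acid C/C=C(/C)C(=O)O
Why: Yamaguchi-type esterification through the mixed anhydride, run without a nucleophilic catalyst so that the Z geometry of the angelate is kept, should acylate both remaining neopentyl hydroxyls.

Compound list

1 | (S)-pantolactone, (3S)-3-hydroxy-4,4-dimethyloxolan-2-one | CC1(C)COC(=O)[C@H]1O | starting material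
2 | (3S)-3-(tert-butyldimethylsilyloxy)-4,4-dimethyloxolan-2-one | CC1(C)COC(=O)[C@H]1O[Si](C)(C)C(C)(C)C | intermediate
3 | (2S)-2-(tert-butyldimethylsilyloxy)-4-hydroxy-N-methoxy-N,3,3-trimethylbutanamide | CON(C)C(=O)[C@@H](O[Si](C)(C)C(C)(C)C)C(C)(C)CO | intermediate
4 | (2S)-2-(tert-butyldimethylsilyloxy)-N-methoxy-N,3,3-trimethyl-4-oxobutanamide | CON(C)C(=O)[C@@H](O[Si](C)(C)C(C)(C)C)C(C)(C)C=O | intermediate
5 | (2S,4E)-2-(tert-butyldimethylsilyloxy)-N-methoxy-N,3,3-trimethylhepta-4,6-dienamide | CON(C)C(=O)[C@@H](O[Si](C)(C)C(C)(C)C)C(C)(C)/C=C/C=C | intermediate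
6 | (2S,4E)-2-(tert-butyldimethylsilyloxy)-3,3-dimethylhepta-4,6-dienal | O=C[C@@H](O[Si](C)(C)C(C)(C)C)C(C)(C)/C=C/C=C | intermediate
7 | methacrylic acid | C=C(C)C(=O)O | starting material
8 | triphenylphosphine hydrobromide | [Br-].[PH+](c1ccccc1)(c1ccccc1)c1ccccc1 | starting material
9 | (2-carboxypropyl)triphenylphosphonium bromide, racemic | CC(C[P+](c1ccccc1)(c1ccccc1)c1ccccc1)C(=O)O.[Br-] | intermediate
10 | sodium 2-methyl-3-(triphenylphosphoranylidene)propanoate, the carboxylate ylide | CC(C=P(c1ccccc1)(c1ccccc1)c1ccccc1)C(=O)[O-].[Na+] | intermediate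
11 | (3Z,5R,7E)-5-(tert-butyldimethylsilyloxy)-2,6,6-trimethyldeca-3,7,9-trienoic acid, both C2 epimers | CC(/C=C\[C@@H](O[Si](C)(C)C(C)(C)C)C(C)(C)/C=C/C=C)C(=O)O | intermediate
12 | (3Z,5R,7E)-5-(tert-butyldimethylsilyloxy)-2,6,6-trimethyldeca-3,7,9-trienoyl chloride | CC(/C=C\[C@@H](O[Si](C)(C)C(C)(C)C)C(C)(C)/C=C/C=C)C(=O)Cl | intermediate
13 | (3Z,5R,7E)-5-(tert-butyldimethylsilyloxy)-2,6,6-trimethyldeca-1,3,7,9-tetraen-1-one, the vinylketene | CC(/C=C\[C@@H](O[Si](C)(C)C(C)(C)C)C(C)(C)/C=C/C=C)=C=O | intermediate
14 | 4-(tert-butyldimethylsilyloxy)-7-ethenyl-1,5,5-trimethylbicyclo[4.1.1]oct-2-en-8-one (C11 ketone in the cyclobutane C4–C5–C11–C10; C4 vinyl trans to C6 and pointing toward C11; C8=C9 alkene; C7–O on the C4 side) | CC(C)(C)[Si](C)(C)O[C@@H]1C=C[C@]2(C)[C@@H](C=C)[C@@H](C2=O)C1(C)C | intermediate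
15 | 3-[4-(tert-butyldimethylsilyloxy)-1,5,5-trimethyl-8-oxobicyclo[4.1.1]oct-2-en-7-yl]propanal, ring centers as in 14 | CC(C)(C)[Si](C)(C)O[C@@H]1C=C[C@]2(C)[C@@H](CCC=O)[C@@H](C2=O)C1(C)C | intermediate
16 | 3-[4-(tert-butyldimethylsilyloxy)-1,5,5-trimethyl-8-oxobicyclo[4.1.1]oct-2-en-7-yl]propanoic acid, ring centers as in 14 | CC(C)(C)[Si](C)(C)O[C@@H]1C=C[C@]2(C)[C@@H](CCC(=O)O)[C@@H](C2=O)C1(C)C | intermediate
17 | 1-phenylethane-1,2-diol, racemic | OCC(O)c1ccccc1 | starting material
18 | 1-phenylethane-1,2-diyl dimethanesulfonate, racemic | CS(=O)(=O)OCC(OS(C)(=O)=O)c1ccccc1 | intermediate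
19 | 1-amino-2-phenylaziridine, racemic | NN1CC1c1ccccc1 | intermediate
20 | 3-[4-(tert-butyldimethylsilyloxy)-1,5,5-trimethyl-8-[(2-phenylaziridin-1-yl)imino]bicyclo[4.1.1]oct-2-en-7-yl]propanoic acid, ring centers as in 14, mixture at the aziridine carbon and the C=N bond | CC(C)(C)[Si](C)(C)O[C@@H]1C=C[C@]2(C)[C@@H](CCC(=O)O)[C@@H](C2=NN3CC3c3ccccc3)C1(C)C | intermediate
21 | Se-phenyl 3-[4-(tert-butyldimethylsilyloxy)-1,5,5-trimethyl-8-[(2-phenylaziridin-1-yl)imino]bicyclo[4.1.1]oct-2-en-7-yl]propaneselenoate, ring centers as in 14 | CC(C)(C)[Si](C)(C)O[C@@H]1C=C[C@]2(C)[C@@H](CCC(=O)[Se]c3ccccc3)[C@@H](C2=NN3CC3c3ccccc3)C1(C)C | intermediate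
22 | C1 acyl radical derived from 21 | CC(C)(C)[Si](C)(C)O[C@@H]1C=C[C@]2(C)[C@@H](CC[C]=O)[C@@H](C2=NN3CC3c3ccccc3)C1(C)C | intermediate
23 | C11 bridgehead radical of the tricyclic ketone | CC(C)(C)[Si](C)(C)O[C@@H]1C=C[C@]2(C)[C@@H]3[C@@H]([C]2C(=O)CC3)C1(C)C | intermediate
24 | 7-(tert-butyldimethylsilyloxy)-3-demethyllongipin-8-en-1-one (C7–O on the C4 side) | CC(C)(C)[Si](C)(C)O[C@@H]1C=C[C@]2(C)[C@@H]3[C@@H]([C@H]2C(=O)CC3)C1(C)C | intermediate
25 | 7-(tert-butyldimethylsilyloxy)-3-demethyllongipina-2,8-dien-1-one | CC(C)(C)[Si](C)(C)O[C@@H]1C=C[C@]2(C)[C@@H]3[C@@H]([C@H]2C(=O)C=C3)C1(C)C | intermediate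
26 | 7-(tert-butyldimethylsilyloxy)longipin-8-en-1-one (C3 methyl on the C5 side) | CC(C)(C)[Si](C)(C)O[C@@H]1C=C[C@]2(C)[C@@H]3[C@@H]([C@H]2C(=O)C[C@H]3C)C1(C)C | intermediate
27 | 7-(tert-butyldimethylsilyloxy)-8,9-dihydroxylongipinan-1-one (C8–O and C9–O on the C11 side, trans to C7–O) | CC(C)(C)[Si](C)(C)O[C@@H]1[C@@H](O)[C@@H](O)[C@]2(C)[C@@H]3[C@@H]([C@H]2C(=O)C[C@H]3C)C1(C)C | intermediate
28 | 7,8,9-trihydroxylongipinan-1-one | O[C@@H]1[C@@H](O)[C@@H](O)[C@]2(C)[C@@H]3[C@@H]([C@H]2C(=O)C[C@H]3C)C1(C)C | intermediate
29 | 8-acetoxy-7,9-dihydroxylongipinan-1-one | O[C@@H]1[C@@H](OC(C)=O)[C@@H](O)[C@]2(C)[C@@H]3[C@@H]([C@H]2C(=O)C[C@H]3C)C1(C)C | intermediate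
30 | 8-acetoxy-7,9-bis(angeloyloxy)longipinan-1-one, CNP0197834.1 | C/C=C(/C)C(=O)O[C@@H]1[C@@H](OC(C)=O)[C@@H](OC(=O)/C(C)=C\C)[C@]2(C)[C@@H]3[C@@H]([C@H]2C(=O)C[C@H]3C)C1(C)C | target

Total step count: 21. Longest linear sequence: 18 steps (steps 1–5, 7–10, 13–21).

Steps most likely to fail

1. Step 8. The Z-dienylketene can be consumed by a sigmatropic [1,5]-hydrogen shift from C7–H to the ketene carbon, closure of the seven-membered ring can be slower than ketene dimerization, and the facial selectivity with respect to C7 can be low. Fallback from 11, through acyl chloride 12 as in step 8, back to 14: 12 is condensed with (2R,5R)-2,5-dimethylpyrrolidine and Et3N to the amide F1. Tf2O and 2,6-di-tert-butyl-4-methylpyridine in 1,2-dichloroethane at room temperature give the keteniminium triflate F2. A stepwise cationic [2+2] cycloaddition, run below the temperature range of the sigmatropic shift, gives the cyclobutaniminium triflate F3, in which the C2-symmetric auxiliary and not C7 decides the face of C10. Hydrolysis with aqueous NaHCO3 returns to 14.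

2. Step 15. The acyl radical can be reduced to the aldehyde or lose CO before it cyclizes, and the aziridinylimine can fragment thermally to a diazoalkane. Fallback from keto aldehyde 15 back to 24, closing the same C1–C11 bond by polar chemistry: a triazolium carbene catalyst with DBU in THF effects an intramolecular crossed benzoin addition of the aldehyde to the cyclobutanone and gives the bridgehead α-hydroxy ketone F4. Acylation with methyl chlorooxoacetate and pyridine gives the methyl oxalate F5. Radical deoxygenation with Bu3SnH and AIBN in toluene at 110 °C returns to 24.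

3. Step 21. The angelate can isomerize to the tiglate under basic acylation, the C8 acetyl group can migrate to C7 or C9, and acylation of the two neopentyl hydroxyls can stay incomplete. Fallback from 29 back to 30: esterification with 2-(diphenoxyphosphoryl)propanoic acid (DCC, DMAP, CH2Cl2) gives the bis(phosphonate) F6. A Z-selective Horner–Wadsworth–Emmons olefination with acetaldehyde (NaH, THF, −78 °C) then builds both angelate double bonds on the esters and returns to 30.

Further compounds

F1 | step 8 | (3Z,5R,7E)-5-(tert-butyldimethylsilyloxy)-1-[(2R,5R)-2,5-dimethylpyrrolidin-1-yl]-2,6,6-trimethyldeca-3,7,9-trien-1-one | CC(/C=C\[C@@H](O[Si](C)(C)C(C)(C)C)C(C)(C)/C=C/C=C)C(=O)N1[C@H](C)CC[C@H]1C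
F2 | step 8 | keteniminium triflate derived from F1 | CC(/C=C\[C@@H](O[Si](C)(C)C(C)(C)C)C(C)(C)/C=C/C=C)=C=[N+]1[C@H](C)CC[C@H]1C.[O-]S(=O)(=O)C(F)(F)F
F3 | step 8 | cyclobutaniminium triflate, the (2R,5R)-2,5-dimethylpyrrolidinium-ylidene analogue of 14 | CC(C)(C)[Si](C)(C)O[C@@H]1C=C[C@]2(C)[C@@H](C=C)[C@@H](C2=[N+]3[C@H](C)CC[C@H]3C)C1(C)C.[O-]S(=O)(=O)C(F)(F)F
F4 | step 15 | 7-(tert-butyldimethylsilyloxy)-11-hydroxy-3-demethyllongipin-8-en-1-one | CC(C)(C)[Si](C)(C)O[C@@H]1C=C[C@]2(C)[C@@H]3[C@@H]([C@@]2(O)C(=O)CC3)C1(C)C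
F5 | step 15 | methyl oxalate of F4 at the C11 oxygen | CC(C)(C)[Si](C)(C)O[C@@H]1C=C[C@]2(C)[C@@H]3[C@@H]([C@@]2(OC(=O)C(=O)OC)C(=O)CC3)C1(C)C
F6 | step 21 | 8-acetoxy-7,9-bis[2-(diphenoxyphosphoryl)propanoyloxy]longipinan-1-one | CC(P(=O)(Oc4ccccc4)Oc4ccccc4)C(=O)O[C@@H]1[C@@H](OC(C)=O)[C@@H](OC(=O)C(C)P(=O)(Oc4ccccc4)Oc4ccccc4)[C@]2(C)[C@@H]3[C@@H]([C@H]2C(=O)C[C@H]3C)C1(C)C
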